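Each ring carries the tether on C1 with its oxygens on C3 and C5, the pattern of a 5-alkylcyclohexane-1,3-dione. Rings A (the acetoxy ring) and B are therefore both cut at C1–C6 and C4–C5 into a methyl enone and dimethyl malonate; the C16 tether plus the two C1 atoms is the C18 chain of (Z)-octadec-9-enedioic acid. One base-mediated operation on a symmetrical C24 bis-(E)-enone that already holds the central Z-olefin forms four C–C bonds, closes both six-membered rings and sheds the surplus ester as CO2. Late aromatization through silyl dienol ethers, desilylation and a single acetylation complete the target.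

Key step: step 4

Remark: the diacid starting material is assumed to be geometrically pure Z; the non-aromatic ring intermediates form as stereoisomer mixtures at CH centres that are all erased on aromatization, so their SMILES specify only the olefin geometry.

Step 1
Reactants: 1 (Z)-octadec-9-enedioic acid
Product: 2 (Z)-octadec-9-ene-1,18-diol
Conditions: LiAlH4, THF, 0 °C to reflux; then H2O, aq. NaOH
Reagents that add atoms: none
Why: Hydride reduction of both carboxylic acids with LiAlH4 should stop cleanly at the primary alcohols, and the isolated, unpolarized Z-olefin is not attacked by a nucleophilic hydride.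

Step 2
Reactants: 2 (Z)-octadec-9-ene-1,18-diol
Product: 3 (Z)-octadec-9-enedial
Conditions: (COCl)2, DMSO, CH2Cl2, −78 °C; Et3N, −78 to 0 °C; crude product used at once
Reagents that add atoms: none
Why: Swern oxidation should take both primary alcohols to aldehydes without over-oxidation, because both hydroxyls are activated as alkoxysulfonium ions before base is added, which leaves no hydroxy aldehyde to form hemiacetal-derived esters, and the olefin is inert.

Step 3
Reactants: 3 (Z)-octadec-9-enedial; 4 1-(triphenylphosphoranylidene)propan-2-one
Product: 5 (3E,12Z,21E)-tetracosa-3,12,21-triene-2,23-dione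
Conditions: 4 (2.5 equiv), THF, reflux
Reagents that add atoms: none
Why: Wittig olefination with a ketone-stabilized ylide should give the E-enone at both termini, and the weakly basic ylide neither enolizes the aldehyde nor disturbs the central Z-olefin.

Step 4
Reactants: 5 (3E,12Z,21E)-tetracosa-3,12,21-triene-2,23-dione; 6 dimethyl malonate
Product: 10 (Z)-1,16-bis(3,5-dioxocyclohexyl)hexadec-8-ene, via bis-Michael adduct 7 (not isolated), via bis(keto ester) 8 (not isolated), via bis(keto acid) 9 (not isolated)
Conditions: NaOMe (2.5 equiv), 6 (2.5 equiv), MeOH–THF, reflux; then aq. NaOH, reflux; then aq. HCl to pH 1, reflux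
Reagents that add atoms: none
Why: Methoxide forms the malonate anion, which adds to the β-carbon of each enone (ring bond C1–C6); proton transfer then gives the CH3-derived ketone enolate, which attacks one malonate ester and expels methoxide (ring bond C4–C5), and the cyclized β-dicarbonyl is held as its sodium enolate, which pulls both equilibria forward. The closest known reaction type is the Michael–Claisen (Dieckmann-type) annulation of malonate with methyl enones used for dimedone and 5-alkylcyclohexane-1,3-diones, with hydrolysis and decarboxylation in the same pot. Each of the two rings closes in the 6-(enolexo)-exo-trig mode. The transient stereocentres at the tether-bearing and ester-bearing ring carbons need no control, because hydroxide and then hot dilute acid remove the ester as CO2 and leave a ring with a mirror plane through the tether carbon, so the product has no stereocentre. Two selectivities are required, attack at the β-carbon and not at the carbonyl carbon, and closure from the terminal methyl enolate and not from the internal CH2 enolate; the first follows from reversible 1,2-addition of a stabilized carbanion, the second from ring size, since the internal enolate could only reach a four-membered ring. The isolated Z-olefin should pass unchanged through alkoxide, hydroxide and dilute aqueous acid.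

Step 5
Reactants: 10 (Z)-1,16-bis(3,5-dioxocyclohexyl)hexadec-8-ene
Product: 11 (Z)-1,16-bis[3,5-bis(tert-butyldimethylsilyloxy)cyclohexa-2,4-dien-1-yl]hexadec-8-ene
Conditions: TBSOTf (4.8 equiv), Et3N, CH2Cl2, 0 °C to rt
Reagents that add atoms: tert-butyldimethylsilyl trifluoromethanesulfonate, CC(C)(C)[Si](C)(C)OS(=O)(=O)C(F)(F)F
Why: Soft enolization with silyl triflate and amine: O-silylation of the enolized dione gives the 3-silyloxy enone, a second silyl transfer to its carbonyl oxygen makes a bis(silyloxy)allyl cation, and Et3N removes a proton from a ring CH2 to give the conjugated bis(silyl dienol ether); only one conjugated constitution is possible per ring.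

Step 6
Reactants: 11 (Z)-1,16-bis[3,5-bis(tert-butyldimethylsilyloxy)cyclohexa-2,4-dien-1-yl]hexadec-8-ene
Product: 12 (Z)-1,16-bis[3,5-bis(tert-butyldimethylsilyloxy)phenyl]hexadec-8-ene
Conditions: DDQ (2.4 equiv), 2,4,6-collidine, PhMe, 0 °C to rt
Reagents that add atoms: none
Why: Quinone dehydrogenation of a cyclohexadiene to an arene: DDQ abstracts hydride from the ring CH bearing the tether to give a cation stabilized by both silyloxy groups, which loses a proton from the adjacent CH2 and aromatizes, while the isolated olefin offers no comparably activated C–H and collidine buffers the acidic hydroquinone.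

Step 7
Reactants: 12 (Z)-1,16-bis[3,5-bis(tert-butyldimethylsilyloxy)phenyl]hexadec-8-ene
Product: 13 (Z)-1,16-bis(3,5-dihydroxyphenyl)hexadec-8-ene
Conditions: Bu4NF, AcOH, THF, 0 °C to rt, under Ar
Reagents that add atoms: none
Why: Fluoride-induced cleavage of aryl silyl ethers, driven by Si–F bond formation and buffered with AcOH, should release the four phenols in neutral form and not as oxidation-prone phenoxides.

Step 8
Reactants: 13 (Z)-1,16-bis(3,5-dihydroxyphenyl)hexadec-8-ene
Product: 14 3-[(Z)-16-(3,5-dihydroxyphenyl)hexadec-8-en-1-yl]-5-hydroxyphenyl acetate (oncostemonol B)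
Conditions: Ac2O (0.9 equiv, slow addition), pyridine, THF, −10 °C
Reagents that add atoms: acetic anhydride, CC(=O)OC(C)=O
Why: Acylation of a phenol by Ac2O with pyridine: the four hydroxyls are equivalent by symmetry, so the first acyl transfer can only give the target, and a deficiency of anhydride at low temperature should keep higher acetates minor, with unreacted 13 recovered and over-acetylated material returned to 13 by K2CO3/MeOH.

Compound list
1 | (Z)-octadec-9-enedioic acid | OC(=O)CCCCCCC/C=C\CCCCCCCC(=O)O | starting material
2 | (Z)-octadec-9-ene-1,18-diol | OCCCCCCCC/C=C\CCCCCCCCO | intermediate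
3 | (Z)-octadec-9-enedial | O=CCCCCCCC/C=C\CCCCCCCC=O | intermediate
4 | 1-(triphenylphosphoranylidene)propan-2-one | CC(=O)C=P(c1ccccc1)(c1ccccc1)c1ccccc1 | starting material
5 | (3E,12Z,21E)-tetracosa-3,12,21-triene-2,23-dione | CC(=O)/C=C/CCCCCCC/C=C\CCCCCCC/C=C/C(C)=O | intermediate
6 | dimethyl malonate | COC(=O)CC(=O)OC | starting material
7 | tetramethyl (Z)-2,19-bis(2-oxopropyl)icos-10-ene-1,1,20,20-tetracarboxylate (bis-Michael adduct, stereoisomer mixture, not isolated) | COC(=O)C(C(=O)OC)C(CC(C)=O)CCCCCCC/C=C\CCCCCCCC(CC(C)=O)C(C(=O)OC)C(=O)OC | intermediate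
8 | dimethyl 6,6'-[(Z)-hexadec-8-ene-1,16-diyl]bis(2,4-dioxocyclohexane-1-carboxylate) (bis(keto ester), present as its disodium enolate, stereoisomer mixture, not isolated) | COC(=O)C1C(=O)CC(=O)CC1CCCCCCC/C=C\CCCCCCCC1CC(=O)CC(=O)C1C(=O)OC | intermediate
9 | 6,6'-[(Z)-hexadec-8-ene-1,16-diyl]bis(2,4-dioxocyclohexane-1-carboxylic acid) (bis(keto acid), stereoisomer mixture, not isolated) | OC(=O)C1C(=O)CC(=O)CC1CCCCCCC/C=C\CCCCCCCC1CC(=O)CC(=O)C1C(=O)O | intermediate
10 | (Z)-1,16-bis(3,5-dioxocyclohexyl)hexadec-8-ene | O=C1CC(=O)CC(CCCCCCC/C=C\CCCCCCCC2CC(=O)CC(=O)C2)C1 | intermediate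
11 | (Z)-1,16-bis[3,5-bis(tert-butyldimethylsilyloxy)cyclohexa-2,4-dien-1-yl]hexadec-8-ene (stereoisomer mixture at the two ring CH centres) | CC(C)(C)[Si](C)(C)OC1=CC(O[Si](C)(C)C(C)(C)C)=CC(CCCCCCC/C=C\CCCCCCCC2CC(O[Si](C)(C)C(C)(C)C)=CC(O[Si](C)(C)C(C)(C)C)=C2)C1 | intermediate
12 | (Z)-1,16-bis[3,5-bis(tert-butyldimethylsilyloxy)phenyl]hexadec-8-ene | CC(C)(C)[Si](C)(C)Oc1cc(O[Si](C)(C)C(C)(C)C)cc(CCCCCCC/C=C\CCCCCCCc2cc(O[Si](C)(C)C(C)(C)C)cc(O[Si](C)(C)C(C)(C)C)c2)c1 | intermediate
13 | (Z)-1,16-bis(3,5-dihydroxyphenyl)hexadec-8-ene | Oc1cc(O)cc(CCCCCCC/C=C\CCCCCCCc2cc(O)cc(O)c2)c1 | intermediate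
14 | 3-[(Z)-16-(3,5-dihydroxyphenyl)hexadec-8-en-1-yl]-5-hydroxyphenyl acetate (oncostemonol B) | CC(=O)Oc1cc(O)cc(CCCCCCC/C=C\CCCCCCCc2cc(O)cc(O)c2)c1 | target

Total step count: 8. Longest linear sequence: 8 steps (fully linear from 1).

Steps most likely to fail

Step 4. The bis-enone may oligomerize through intermolecular addition of ketone enolates to enone termini, or the sequence may stall after only one ring has closed. The fallback builds the same rings by the complementary Michael–Dieckmann pairing, which has no enolizable enone in the flask. It sets out from dialdehyde 3, which is olefinated with methyl (triphenylphosphoranylidene)acetate in CH2Cl2 at room temperature to dimethyl (2E,11Z,20E)-docosa-2,11,20-trienedioate F1. Methyl acetoacetate and NaOMe in refluxing MeOH should add to both enoates to give dimethyl (Z)-2,21-diacetyl-3,20-bis(2-methoxy-2-oxoethyl)docos-11-enedioate F2. In the same pot the methyl ketone enolate of F2 closes onto the chain ester to give the bis(keto ester) 8. Aqueous NaOH and then hot aqueous HCl, as in step 4, lead through 9 to dione 10, where the route is rejoined.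

Step 6. Protodesilylation of the dienol ethers by the acidic hydroquinone may outrun hydride abstraction, or covalent quinone adducts may accumulate without collapsing to the arene. The fallback moves the dehydrogenation to a palladium enolate pathway of the Saegusa–Ito type. It sets out from 11, which with Pd(OAc)2 in MeCN at room temperature should undergo transmetalation of one silyl enol ether per ring, β-hydride elimination and tautomerization to (Z)-1,16-bis[3-(tert-butyldimethylsilyloxy)-5-hydroxyphenyl]hexadec-8-ene F3. The 1,2-disubstituted olefin is expected to be a poor ligand under these conditions. Bu4NF/AcOH as in step 7 then gives tetraol 13, where the route is rejoined.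

Step 8. Statistical over-acylation and acetyl scrambling among polar, poorly separable polyphenols may make isolation of the monoacetate impractical. The fallback moves the desymmetrization to the silyl ether stage, where all components are non-polar and easily separated. It sets out from 12, which is treated with a deficiency of Bu4NF in THF at −40 °C to unveil a single phenol, giving 3-{(Z)-16-[3,5-bis(tert-butyldimethylsilyloxy)phenyl]hexadec-8-en-1-yl}-5-(tert-butyldimethylsilyloxy)phenol F4, with unreacted 12 recycled. Ac2O and pyridine then acetylate the only free hydroxyl completely to 3-{(Z)-16-[3,5-bis(tert-butyldimethylsilyloxy)phenyl]hexadec-8-en-1-yl}-5-(tert-butyldimethylsilyloxy)phenyl acetate F5. HF·pyridine in THF/pyridine should remove the three silyl groups without touching the aryl acetate and deliver the target 14.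

Further compounds
F1 | step 4 | dimethyl (2E,11Z,20E)-docosa-2,11,20-trienedioate | COC(=O)/C=C/CCCCCCC/C=C\CCCCCCC/C=C/C(=O)OC
F2 | step 4 | dimethyl (Z)-2,21-diacetyl-3,20-bis(2-methoxy-2-oxoethyl)docos-11-enedioate (stereoisomer mixture, not isolated) | COC(=O)C(C(C)=O)C(CC(=O)OC)CCCCCCC/C=C\CCCCCCCC(CC(=O)OC)C(C(C)=O)C(=O)OC
F3 | step 6 | (Z)-1,16-bis[3-(tert-butyldimethylsilyloxy)-5-hydroxyphenyl]hexadec-8-ene | CC(C)(C)[Si](C)(C)Oc1cc(O)cc(CCCCCCC/C=C\CCCCCCCc2cc(O)cc(O[Si](C)(C)C(C)(C)C)c2)c1
F4 | step 8 | 3-{(Z)-16-[3,5-bis(tert-butyldimethylsilyloxy)phenyl]hexadec-8-en-1-yl}-5-(tert-butyldimethylsilyloxy)phenol | CC(C)(C)[Si](C)(C)Oc1cc(O)cc(CCCCCCC/C=C\CCCCCCCc2cc(O[Si](C)(C)C(C)(C)C)cc(O[Si](C)(C)C(C)(C)C)c2)c1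
F5 | step 8 | 3-{(Z)-16-[3,5-bis(tert-butyldimethylsilyloxy)phenyl]hexadec-8-en-1-yl}-5-(tert-butyldimethylsilyloxy)phenyl acetate | CC(=O)Oc1cc(O[Si](C)(C)C(C)(C)C)cc(CCCCCCC/C=C\CCCCCCCc2cc(O[Si](C)(C)C(C)(C)C)cc(O[Si](C)(C)C(C)(C)C)c2)c1
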